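## Retrosynthetic overview
1. 18 ⇐ 17 by hydrogenolysis of the two B-ring benzyl ethers; 17 ⇐ 15 by chelation-controlled cleavage of the 5-OMe only.
2. Ring C is the only ring formed (rings A and B are bought as arenes). It comes from cyclodehydration of the α-methoxy-1,3-diketone 14, which already carries the 3-OMe.
3. 14 ⇐ C-acylation of the polyanion of ω-methoxyacetophenone 8 (ring A) with aroyl chloride 12 (ring B).
4. 8 ⇐ Elbs para-hydroxylation of 6 ⇐ selective ortho-demethylation of 4 ⇐ ortho-lithiated 1,2,3,5-tetramethoxybenzene 1 + Weinreb amide 2.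
5. 12 ⇐ methyl 3,5-dihydroxy-4-methoxybenzoate 9 (benzylation, saponification, chlorination).

Assumption: the target has no stereocentre and no stereogenic double bond, so "single enantiomer" needs no stereocontrol. Compounds 1, 2 and 9 are taken as catalogue chemicals.

## Route

Step 1
Reactants: 1 1,2,3,5-tetramethoxybenzene; 2 N,2-dimethoxy-N-methylacetamide
Product: 4 2-methoxy-1-(2,3,4,6-tetramethoxyphenyl)ethan-1-one, via 2,3,4,6-tetramethoxyphenyllithium 3 (not isolated)
Conditions: n-BuLi, TMEDA, THF, 0 °C to rt; then 2, −78 °C to 0 °C; 1 M HCl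
Reagents that add atoms: none
Why: Directed ortho-metalation removes one of the two equivalent ring protons, each flanked by two OMe groups, and the Weinreb ketone synthesis stops cleanly at the ketone. This also avoids the decarbonylation that methoxyacetyl chloride suffers under Friedel–Crafts conditions.

Step 2
Reactants: 4 2-methoxy-1-(2,3,4,6-tetramethoxyphenyl)ethan-1-one
Product: 6 1-(2-hydroxy-3,4,6-trimethoxyphenyl)-2-methoxyethan-1-one, via aryloxydichloroborane chelate 5 (not isolated)
Conditions: BCl3 (1.1 equiv), CH2Cl2, −78 °C to 0 °C; H2O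
Reagents that add atoms: none
Why: In this chelation-controlled Lewis-acid ether cleavage, BCl3 bound to the ketone cleaves one ortho-OMe through a six-membered chelate. The 2-OMe goes first because the 3-OMe buttresses it out of plane (the same selectivity as in AlCl3 acylations of 1), and chelate 5 blocks a second cleavage.

Step 3
Reactants: 6 1-(2-hydroxy-3,4,6-trimethoxyphenyl)-2-methoxyethan-1-one
Product: 8 1-(2,5-dihydroxy-3,4,6-trimethoxyphenyl)-2-methoxyethan-1-one, via potassium aryl sulfate 7 (not isolated)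
Conditions: K2S2O8, aq KOH, 10–20 °C, 24 h, N2; acidify and extract unreacted 6; then conc. HCl, 85 °C
Reagents that add atoms: potassium peroxodisulfate, [K+].[K+].[O-]S(=O)(=O)OOS(=O)(=O)[O-]
Why: In the Elbs persulfate oxidation the phenolate attacks peroxodisulfate through the carbon para to O⁻, which is the only free ring position. Acid hydrolysis of sulfate 7 then releases hydroquinone 8, and unreacted 6 is recycled.

Step 4
Reactants: 9 methyl 3,5-dihydroxy-4-methoxybenzoate
Product: 11 3,5-bis(benzyloxy)-4-methoxybenzoic acid, via methyl 3,5-bis(benzyloxy)-4-methoxybenzoate 10 (not isolated)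
Conditions: BnBr, K2CO3, DMF, 60 °C; then aq KOH, MeOH, 60 °C; HCl
Reagents that add atoms: benzyl bromide, BrCc1ccccc1; potassium hydroxide, [K+].[OH-]
Why: Williamson ether synthesis on both phenols followed by one-pot saponification gives an acid whose protecting groups survive strong base and come off by hydrogenolysis without touching any OMe.

Step 5
Reactants: 11 3,5-bis(benzyloxy)-4-methoxybenzoic acid
Product: 12 3,5-bis(benzyloxy)-4-methoxybenzoyl chloride
Conditions: (COCl)2, cat. DMF, CH2Cl2, 0 °C to rt; evaporate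
Reagents that add atoms: oxalyl chloride, ClC(=O)C(=O)Cl
Why: Acid chloride formation through the catalytic Vilsmeier-type chloroiminium species is mild, gives only gaseous by-products and leaves aryl benzyl and methyl ethers untouched.

Step 6
Reactants: 8 1-(2,5-dihydroxy-3,4,6-trimethoxyphenyl)-2-methoxyethan-1-one; 12 3,5-bis(benzyloxy)-4-methoxybenzoyl chloride
Product: 15 2-[3,5-bis(benzyloxy)-4-methoxyphenyl]-6-hydroxy-3,5,7,8-tetramethoxy-4H-chromen-4-one, via trilithium enolate-bisphenolate 13 (not isolated), via alpha-methoxy-1,3-diketone 14 (not isolated)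
Conditions: LiHMDS (4.2 equiv), THF, −78 to −10 °C; 12 (1.0 equiv), −78 °C to rt; 1 M HCl; crude in AcOH, cat. H2SO4 (0.5 vol %), 60 °C
Reagents that add atoms: none
Why: This is a Claisen-type C-acylation of the polylithiated hydroxyacetophenone, a direct variant of the Baker–Venkataraman route in which any 2-O-aroyl ester rearranges to the same diketone. Acid cyclodehydration through the only ortho-OH then closes ring C and destroys the racemic, labile CH(OMe) centre of 14.

Step 7
Reactants: 15 2-[3,5-bis(benzyloxy)-4-methoxyphenyl]-6-hydroxy-3,5,7,8-tetramethoxy-4H-chromen-4-one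
Product: 17 2-[3,5-bis(benzyloxy)-4-methoxyphenyl]-5,6-dihydroxy-3,7,8-trimethoxy-4H-chromen-4-one, via 5-O-dichloroaluminium chelate 16 (not isolated)
Conditions: anhydrous AlCl3, MeCN, 60 °C; then 2 M HCl
Reagents that add atoms: none
Why: In this chelation-controlled peri-demethylation, nitrile-tempered AlCl3 cleaves only the 5-OMe, which forms a six-membered chelate with the C4 carbonyl next to the 6-O–Al group. The 3-, 7-, 8- and 4'-OMe groups react much more slowly, and any premature loss of benzyl is harmless because benzyl is removed in the next step.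

Step 8
Reactants: 17 2-[3,5-bis(benzyloxy)-4-methoxyphenyl]-5,6-dihydroxy-3,7,8-trimethoxy-4H-chromen-4-one
Product: 18 5,6,3',5'-tetrahydroxy-3,7,8,4'-tetramethoxyflavone
Conditions: H2 (1 atm), 10% Pd/C, degassed EtOAc–MeOH, rt
Reagents that add atoms: none
Why: Catalytic hydrogenolysis cleaves both benzylic C–O bonds under neutral conditions, so no Wessely–Moser isomerisation can occur. The tetrasubstituted C2=C3 bond, the methyl ethers and the pyranone are left intact, and no stereocentre is present or created.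

## Compound list
Compound 14 is racemic and configurationally labile; all other compounds have no stereocentre.

1 | 1,2,3,5-tetramethoxybenzene | COc1cc(OC)c(OC)c(OC)c1 | starting material
2 | N,2-dimethoxy-N-methylacetamide | COCC(=O)N(C)OC | starting material
3 | 2,3,4,6-tetramethoxyphenyllithium | [Li]c1c(OC)cc(OC)c(OC)c1OC | intermediate
4 | 2-methoxy-1-(2,3,4,6-tetramethoxyphenyl)ethan-1-one | COCC(=O)c1c(OC)cc(OC)c(OC)c1OC | intermediate
5 | dichloro[3,4,6-trimethoxy-2-(methoxyacetyl)phenoxy]borane (chelate) | COCC(=O)c1c(OC)cc(OC)c(OC)c1OB(Cl)Cl | intermediate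
6 | 1-(2-hydroxy-3,4,6-trimethoxyphenyl)-2-methoxyethan-1-one | COCC(=O)c1c(OC)cc(OC)c(OC)c1O | intermediate
7 | potassium 4-hydroxy-2,5,6-trimethoxy-3-(methoxyacetyl)phenyl sulfate | COCC(=O)c1c(OC)c(OS(=O)(=O)[O-])c(OC)c(OC)c1O.[K+] | intermediate
8 | 1-(2,5-dihydroxy-3,4,6-trimethoxyphenyl)-2-methoxyethan-1-one | COCC(=O)c1c(OC)c(O)c(OC)c(OC)c1O | intermediate
9 | methyl 3,5-dihydroxy-4-methoxybenzoate | COC(=O)c1cc(O)c(OC)c(O)c1 | starting material
10 | methyl 3,5-bis(benzyloxy)-4-methoxybenzoate | COC(=O)c1cc(OCc2ccccc2)c(OC)c(OCc2ccccc2)c1 | intermediate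
11 | 3,5-bis(benzyloxy)-4-methoxybenzoic acid | OC(=O)c1cc(OCc2ccccc2)c(OC)c(OCc2ccccc2)c1 | intermediate
12 | 3,5-bis(benzyloxy)-4-methoxybenzoyl chloride | ClC(=O)c1cc(OCc2ccccc2)c(OC)c(OCc2ccccc2)c1 | intermediate
13 | trilithium enolate-bisphenolate of 8 | [Li]OC(=COC)c1c(OC)c(O[Li])c(OC)c(OC)c1O[Li] | intermediate
14 | 1-[3,5-bis(benzyloxy)-4-methoxyphenyl]-3-(2,5-dihydroxy-3,4,6-trimethoxyphenyl)-2-methoxypropane-1,3-dione (racemic) | COC(C(=O)c1cc(OCc2ccccc2)c(OC)c(OCc2ccccc2)c1)C(=O)c1c(OC)c(O)c(OC)c(OC)c1O | intermediate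
15 | 2-[3,5-bis(benzyloxy)-4-methoxyphenyl]-6-hydroxy-3,5,7,8-tetramethoxy-4H-chromen-4-one | COc1c(OCc2ccccc2)cc(cc1OCc1ccccc1)-c1oc2c(OC)c(OC)c(O)c(OC)c2c(=O)c1OC | intermediate
16 | 5-O-dichloroaluminium chelate of 17 | COc1c(OCc2ccccc2)cc(cc1OCc1ccccc1)-c1oc2c(OC)c(OC)c(O)c(O[Al](Cl)Cl)c2c(=O)c1OC | intermediate
17 | 2-[3,5-bis(benzyloxy)-4-methoxyphenyl]-5,6-dihydroxy-3,7,8-trimethoxy-4H-chromen-4-one | COc1c(OCc2ccccc2)cc(cc1OCc1ccccc1)-c1oc2c(OC)c(OC)c(O)c(O)c2c(=O)c1OC | intermediate
18 | 5,6,3',5'-tetrahydroxy-3,7,8,4'-tetramethoxyflavone | COc1c(O)cc(-c2oc3c(OC)c(OC)c(O)c(O)c3c(=O)c2OC)cc1O | target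

## Step count and risks
Total step count: 8. Longest linear sequence: 6 (steps 1, 2, 3, 6, 7, 8).

**Risk 1, step 3.** Elbs oxidations stall at low conversion, and the electron-rich product can over-oxidise. The fallback sets out from 6 and comes back at 8. Vilsmeier–Haack formylation (POCl3, DMF) at the single free ring position, para to the phenol, gives 4-hydroxy-2,5,6-trimethoxy-3-(methoxyacetyl)benzaldehyde F1. Dakin oxidation of this para-hydroxybenzaldehyde (H2O2, aq KOH, 0 °C) proceeds by aryl migration to 4-hydroxy-2,5,6-trimethoxy-3-(methoxyacetyl)phenyl formate F2. F2 is hydrolysed in the same pot to 8. The aldehyde reacts much faster than the hindered, chelated ketone.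

**Risk 2, step 6.** The α-methoxy enolate is hindered, so O-acylation at the 5-phenolate or incomplete C-acylation may compete. The fallback sets out from 8 (using 11 and 12) and comes back at 15.
- Acid 11 and chloride 12 are joined in pyridine to give 3,5-bis(benzyloxy)-4-methoxybenzoic anhydride F3.
- Part of 11 is neutralised with KOH to potassium 3,5-bis(benzyloxy)-4-methoxybenzoate F4.
- Fusing 8 with F3 and F4 at 165–175 °C (Allan–Robinson condensation) builds ring C directly. It also aroylates the 6-OH, giving 2-[3,5-bis(benzyloxy)-4-methoxyphenyl]-3,5,7,8-tetramethoxy-4-oxo-4H-chromen-6-yl 3,5-bis(benzyloxy)-4-methoxybenzoate F5.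
- Brief KOH/EtOH treatment removes the ester and returns 15.

**Risk 3, step 7.** Over-cleavage at 3-, 7- or 4'-OMe, or Lewis-acid-induced benzyl migration, is possible. The fallback sets out from 15 and comes back at 18. The order is reversed and the Lewis acid is dropped. Hydrogenolysis of 15 (H2, Pd/C) first gives 6,3',5'-trihydroxy-3,5,7,8,4'-pentamethoxyflavone F6. The 5-OMe is then removed by Brønsted-acid cleavage (conc. HCl–EtOH, reflux, argon). This attacks only the methoxy group peri to the protonated carbonyl and gives 18 directly. The reaction time is kept short to avoid ring-opening isomerisation.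

## Further compounds
F1 | step 3 | 4-hydroxy-2,5,6-trimethoxy-3-(methoxyacetyl)benzaldehyde | COCC(=O)c1c(OC)c(C=O)c(OC)c(OC)c1O
F2 | step 3 | 4-hydroxy-2,5,6-trimethoxy-3-(methoxyacetyl)phenyl formate | COCC(=O)c1c(OC)c(OC=O)c(OC)c(OC)c1O
F3 | step 6 | 3,5-bis(benzyloxy)-4-methoxybenzoic anhydride | O=C(OC(=O)c1cc(OCc2ccccc2)c(OC)c(OCc2ccccc2)c1)c1cc(OCc2ccccc2)c(OC)c(OCc2ccccc2)c1
F4 | step 6 | potassium 3,5-bis(benzyloxy)-4-methoxybenzoate | [K+].[O-]C(=O)c1cc(OCc2ccccc2)c(OC)c(OCc2ccccc2)c1
F5 | step 6 | 2-[3,5-bis(benzyloxy)-4-methoxyphenyl]-3,5,7,8-tetramethoxy-4-oxo-4H-chromen-6-yl 3,5-bis(benzyloxy)-4-methoxybenzoate | COc1c(OCc2ccccc2)cc(cc1OCc1ccccc1)-c1oc2c(OC)c(OC)c(OC(=O)c3cc(OCc4ccccc4)c(OC)c(OCc4ccccc4)c3)c(OC)c2c(=O)c1OC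
F6 | step 7 | 6,3',5'-trihydroxy-3,5,7,8,4'-pentamethoxyflavone | COc1c(O)cc(cc1O)-c1oc2c(OC)c(OC)c(O)c(OC)c2c(=O)c1OC
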